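**Retrosynthetic overview**

1. The quinone comes from (NH4)2Ce(NO3)6 oxidative dealkylation of a 1-methoxy-4-ethoxy arene; the angelate is put on just before this, and the ring O-methyl that survives is set just after the ring-forming step.
2. The arene comes from a thermal cyclobutenone–ynol ether benzannulation: ethyl 1-propynyl ether supplies the C-methyl carbon and the neighbouring oxygenated carbon (the future C=O flanked by C–Me and C–H), and these are bonded to the carbonyl carbon (future C–OMe) and to the vinylic CH of a 4-methoxy-3-alkenylcyclobut-2-enone.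
3. Enabling feature: the strained four-membered ring C(=O)–CH=C(side chain)–CH(OMe). Its CH(OMe)–C(=O) bond opens electrocyclically (OMe outward) to a vinylketene; its C(=O)–CH= bond, absent from the target, is a temporary bond cleaved in the cascade. The benzenoid oxidation level is a second temporary device, removed by the last step.
4. The cyclobutenone comes from alkenylation of 3-ethoxy-4-methoxycyclobutenone (methoxyketene + ethoxyacetylene [2+2]) with an (S)-2-lithioallyl silyl ether; the stereocentre comes from Brown allylboration of 2-bromoacrolein and the prenyl terminus from cross-metathesis.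
5. Ring order: cyclobutenone (step 1), then a second, transient cyclobutenone and the six-membered carbocycle (both in step 7), then the quinone (step 11).

Key step: step 7

Assumption: the allylborane whose isopinocampheyl groups derive from (+)-α-pinene is taken to add to the Si face of the aldehyde (usual Brown model), which corresponds to the (S)-carbinol; 2-bromoacrolein is prepared fresh because it polymerises on storage.

**Route**

Step 1
Reactants: 1 methoxyacetyl chloride; 2 ethoxyacetylene
Product: 4 3-ethoxy-4-methoxycyclobut-2-en-1-one (racemic), via methoxyketene 3 (not isolated)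
Conditions: Et3N, 2 (2–3 equiv), Et2O, 0 °C to rt, slow addition of 1
Reagents that add atoms: none
Why: Dehydrochlorination gives methoxyketene in situ, which should undergo the regioselective ketene–alkynyl ether [2+2] cycloaddition (nucleophilic alkyne CH carbon to the ketene carbonyl carbon), the standard entry to 3-ethoxycyclobutenones; the new ring stereocentre is racemic and is destroyed in step 7.

Step 2
Reactants: 5 acrolein
Product: 7 2-bromoacrolein, via 2,3-dibromopropanal 6 (not isolated)
Conditions: Br2, CH2Cl2, −78 to 0 °C; then Et3N, 0 °C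
Reagents that add atoms: bromine, BrBr
Why: Bromine addition to the enal followed by E1cB dehydrobromination (bromination–elimination) is the usual preparation of this aldehyde.

Step 3
Reactants: 7 2-bromoacrolein
Product: 9 (3S)-2-bromohexa-1,5-dien-3-ol, via borinate ester 8 (not isolated)
Conditions: (−)-Ipc2B(allyl), Et2O, −78 °C; then NaOH, H2O2, 0 °C to rt
Reagents that add atoms: (−)-B-allyldiisopinocampheylborane, C=CCB([C@@H]1C[C@@H]2C[C@H]([C@H]1C)C2(C)C)[C@@H]1C[C@@H]2C[C@H]([C@H]1C)C2(C)C
Why: Brown asymmetric allylboration through a chair six-membered transition state, in which the isopinocampheyl groups direct allyl transfer to the Si face of the aldehyde and so set the (S)-carbinol centre, the only stereocentre of the target.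

Step 4
Reactants: 9 (3S)-2-bromohexa-1,5-dien-3-ol
Product: 10 {[(3S)-2-bromohexa-1,5-dien-3-yl]oxy}tri(propan-2-yl)silane
Conditions: TIPSOTf, 2,6-lutidine, CH2Cl2, 0 °C
Reagents that add atoms: triisopropylsilyl trifluoromethanesulfonate, CC(C)[Si](OS(=O)(=O)C(F)(F)F)(C(C)C)C(C)C
Why: Silylation of the secondary alcohol with a silyl triflate; the bulky triisopropylsilyl group is chosen because it should resist 1,4 O-to-C migration in the vinyllithium of step 6 and survive steps 5 to 8.

Step 5
Reactants: 10 {[(3S)-2-bromohexa-1,5-dien-3-yl]oxy}tri(propan-2-yl)silane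
Product: 11 {[(3S)-2-bromo-6-methylhepta-1,5-dien-3-yl]oxy}tri(propan-2-yl)silane
Conditions: second-generation Grubbs catalyst RuCl2(=CHPh)(H2IMes)(PCy3) (3 mol %), 2-methyl-2-butene (solvent), 40 °C, sealed
Reagents that add atoms: 2-methyl-2-butene, CC=C(C)C
Why: Olefin cross-metathesis of the monosubstituted alkene with excess 2-methyl-2-butene should convert allyl into prenyl, while the 2-bromo-1,1-disubstituted alkene is inert to the ruthenium carbene and the stereocentre is untouched.

Step 6
Reactants: 11 {[(3S)-2-bromo-6-methylhepta-1,5-dien-3-yl]oxy}tri(propan-2-yl)silane; 4 3-ethoxy-4-methoxycyclobut-2-en-1-one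
Product: 14 4-methoxy-3-[(3S)-6-methyl-3-(triisopropylsilyloxy)hepta-1,5-dien-2-yl]cyclobut-2-en-1-one (both epimers at the ring CH(OMe)), via vinyllithium 12 (not isolated), via tertiary carbinol 13 (not isolated)
Conditions: t-BuLi (2 equiv), Et2O, −78 °C; then 4, −78 °C; then 1 M HCl aq., THF, 0 °C; product kept cold and used directly
Reagents that add atoms: water, O
Why: Bromine–lithium exchange, 1,2-addition to the vinylogous ester and acid-mediated loss of ethanol with carbonyl transposition (Stork–Danheiser-type alkenylation of a 3-alkoxy enone); because the CH(OMe) carbon is bonded to both oxygenated ring carbons, 1,2- and 1,4-addition converge on the same constitution, and the epimeric ring centre is inconsequential.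

Step 7
Reactants: 14 4-methoxy-3-[(3S)-6-methyl-3-(triisopropylsilyloxy)hepta-1,5-dien-2-yl]cyclobut-2-en-1-one; 15 ethyl 1-propynyl ether
Product: 20 3-ethoxy-6-methoxy-2-methyl-5-[(3S)-6-methyl-3-(triisopropylsilyloxy)hepta-1,5-dien-2-yl]phenol, via vinylketene 16 (not isolated), via alkenylcyclobutenone 17 (not isolated), via dienylketene 18 (not isolated), via cyclohexadienone 19 (not isolated)
Conditions: 15 (3 equiv), PhMe (0.1 M), 80 °C then 110 °C, sealed tube
Reagents that add atoms: none
Why: Heating should open the strained enone by conrotatory 4π electrocyclic cleavage of the CH(OMe)–C(=O) bond (methoxy rotating outward) to the (2-methoxyvinyl)ketene 16, which the ynol ether captures by [2+2] cycloaddition to give cyclobutenone 17; a second 4π opening, now of the original C(=O)–CH bond, gives dienylketene 18, whose 6π electrocyclisation and tautomerisation of dienone 19 deliver the phenol. The closest known reaction type is the Danheiser benzannulation of cyclobutenones with alkoxy- or siloxyalkynes. The transient four-membered ring closes by ketene–alkyne [2+2] cycloaddition and the six-membered ring by thermal disrotatory 6π electrocyclic closure of the ketene carbon onto the methoxy-bearing enol ether carbon. No stereocentre is formed: the ring CH(OMe) centre becomes aromatic and the silyl-protected carbinol centre is a spectator. The step needs regiocontrol in the [2+2] event, which the polarisation of the partners secures (the nucleophilic methyl-bearing alkyne carbon bonds to the electrophilic ketene carbonyl carbon, placing C–Me next to the new phenol carbon and C–OEt next to the ring CH). It also needs chemoselectivity over the isolated alkenes, which is expected because an unactivated or tethered prenyl alkene cannot compete with an excess of ynol ether for the ketene, and excess alkyne at moderate dilution suppresses ketene dimerisation.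

Step 8
Reactants: 20 3-ethoxy-6-methoxy-2-methyl-5-[(3S)-6-methyl-3-(triisopropylsilyloxy)hepta-1,5-dien-2-yl]phenol
Product: 21 {[(3S)-2-(5-ethoxy-2,3-dimethoxy-4-methylphenyl)-6-methylhepta-1,5-dien-3-yl]oxy}tri(propan-2-yl)silane
Conditions: MeI, K2CO3, DMF, rt
Reagents that add atoms: iodomethane, CI
Why: Williamson O-methylation of the only acidic site installs the methoxy group that remains on the quinone.

Step 9
Reactants: 21 {[(3S)-2-(5-ethoxy-2,3-dimethoxy-4-methylphenyl)-6-methylhepta-1,5-dien-3-yl]oxy}tri(propan-2-yl)silane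
Product: 22 (3S)-2-(5-ethoxy-2,3-dimethoxy-4-methylphenyl)-6-methylhepta-1,5-dien-3-ol
Conditions: Bu4NF, THF, rt
Reagents that add atoms: none
Why: Fluoride-mediated silyl ether cleavage frees the secondary allylic alcohol, while aryl ethers and alkenes are inert.

Step 10
Reactants: 22 (3S)-2-(5-ethoxy-2,3-dimethoxy-4-methylphenyl)-6-methylhepta-1,5-dien-3-ol; 23 angelic acid
Product: 25 (3S)-2-(5-ethoxy-2,3-dimethoxy-4-methylphenyl)-6-methylhepta-1,5-dien-3-yl (2Z)-2-methylbut-2-enoate, via mixed anhydride 24 (not isolated)
Conditions: 23, 2,4,6-trichlorobenzoyl chloride, Et3N, PhMe, rt; then 22, 80 °C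
Reagents that add atoms: none
Why: Yamaguchi-type mixed-anhydride esterification run without a nucleophilic catalyst, the protocol suited to angelates because it should avoid Z-to-E isomerisation to the tiglate; the carbinol C–O bond is not broken, so the (S) configuration is retained.

Step 11
Reactants: 25 (3S)-2-(5-ethoxy-2,3-dimethoxy-4-methylphenyl)-6-methylhepta-1,5-dien-3-yl (2Z)-2-methylbut-2-enoate
Product: 26 (3S)-2-(5-methoxy-4-methyl-3,6-dioxocyclohexa-1,4-dien-1-yl)-6-methylhepta-1,5-dien-3-yl (2Z)-2-methylbut-2-enoate (target)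
Conditions: (NH4)2Ce(NO3)6 (2.5 equiv), MeCN–H2O, 0 °C
Reagents that add atoms: water, O
Why: Oxidative dealkylation by tetravalent cerium: the arene radical cation should be attacked by water at the two para-related alkoxylated carbons with loss of methanol and ethanol, giving the 1,4-quinone and leaving the third methoxy group as a vinylogous ester, with the ester, the stereocentre and the isolated alkenes as spectators at 0 °C.

**Compound list**

1 | methoxyacetyl chloride | COCC(Cl)=O | starting material
2 | ethoxyacetylene | CCOC#C | starting material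
3 | methoxyketene | COC=C=O | intermediate
4 | 3-ethoxy-4-methoxycyclobut-2-en-1-one (racemic) | CCOC1=CC(=O)C1OC | intermediate
5 | acrolein | C=CC=O | starting material
6 | 2,3-dibromopropanal | BrCC(Br)C=O | intermediate
7 | 2-bromoacrolein | C=C(Br)C=O | intermediate
8 | (3S)-2-bromohexa-1,5-dien-3-yl diisopinocampheylborinate | C=C(Br)[C@H](CC=C)OB([C@@H]1C[C@@H]2C[C@H]([C@H]1C)C2(C)C)[C@@H]1C[C@@H]2C[C@H]([C@H]1C)C2(C)C | intermediate
9 | (3S)-2-bromohexa-1,5-dien-3-ol | C=C(Br)[C@H](CC=C)O | intermediate
10 | {[(3S)-2-bromohexa-1,5-dien-3-yl]oxy}tri(propan-2-yl)silane | C=C(Br)[C@H](CC=C)O[Si](C(C)C)(C(C)C)C(C)C | intermediate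
11 | {[(3S)-2-bromo-6-methylhepta-1,5-dien-3-yl]oxy}tri(propan-2-yl)silane | C=C(Br)[C@H](CC=C(C)C)O[Si](C(C)C)(C(C)C)C(C)C | intermediate
12 | [(3S)-6-methyl-3-(triisopropylsilyloxy)hepta-1,5-dien-2-yl]lithium | [Li]C(=C)[C@H](CC=C(C)C)O[Si](C(C)C)(C(C)C)C(C)C | intermediate
13 | 3-ethoxy-4-methoxy-1-[(3S)-6-methyl-3-(triisopropylsilyloxy)hepta-1,5-dien-2-yl]cyclobut-2-en-1-ol (diastereomer mixture at the ring carbons) | CCOC1=CC(O)(C(=C)[C@H](CC=C(C)C)O[Si](C(C)C)(C(C)C)C(C)C)C1OC | intermediate
14 | 4-methoxy-3-[(3S)-6-methyl-3-(triisopropylsilyloxy)hepta-1,5-dien-2-yl]cyclobut-2-en-1-one (both epimers at the ring CH(OMe)) | COC1C(=O)C=C1C(=C)[C@H](CC=C(C)C)O[Si](C(C)C)(C(C)C)C(C)C | intermediate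
15 | ethyl 1-propynyl ether (1-ethoxyprop-1-yne) | CCOC#CC | starting material
16 | (5S)-3-(methoxymethylidene)-8-methyl-4-methylidene-5-(triisopropylsilyloxy)nona-1,7-dien-1-one, the vinylketene with OMe anti to the ketene CH | CO/C=C(/C=C=O)C(=C)[C@H](CC=C(C)C)O[Si](C(C)C)(C(C)C)C(C)C | intermediate
17 | 3-ethoxy-4-[(1Z,4S)-1-methoxy-7-methyl-3-methylidene-4-(triisopropylsilyloxy)octa-1,6-dien-2-yl]-2-methylcyclobut-2-en-1-one (both epimers at ring C4) | CCOC1=C(C)C(=O)C1/C(=C/OC)C(=C)[C@H](CC=C(C)C)O[Si](C(C)C)(C(C)C)C(C)C | intermediate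
18 | (7S)-3-ethoxy-5-(methoxymethylidene)-2,10-dimethyl-6-methylidene-7-(triisopropylsilyloxy)undeca-1,3,9-trien-1-one, the dienylketene with the ketene carbon cis to the dienyl group | O=C=C(C)/C(OCC)=C\C(=C\OC)C(=C)[C@H](CC=C(C)C)O[Si](C(C)C)(C(C)C)C(C)C | intermediate
19 | 3-ethoxy-6-methoxy-2-methyl-5-[(3S)-6-methyl-3-(triisopropylsilyloxy)hepta-1,5-dien-2-yl]cyclohexa-2,4-dien-1-one (both epimers at C6) | CCOC1=C(C)C(=O)C(OC)C(C(=C)[C@H](CC=C(C)C)O[Si](C(C)C)(C(C)C)C(C)C)=C1 | intermediate
20 | 3-ethoxy-6-methoxy-2-methyl-5-[(3S)-6-methyl-3-(triisopropylsilyloxy)hepta-1,5-dien-2-yl]phenol | CCOc1cc(C(=C)[C@H](CC=C(C)C)O[Si](C(C)C)(C(C)C)C(C)C)c(OC)c(O)c1C | intermediate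
21 | {[(3S)-2-(5-ethoxy-2,3-dimethoxy-4-methylphenyl)-6-methylhepta-1,5-dien-3-yl]oxy}tri(propan-2-yl)silane | CCOc1cc(C(=C)[C@H](CC=C(C)C)O[Si](C(C)C)(C(C)C)C(C)C)c(OC)c(OC)c1C | intermediate
22 | (3S)-2-(5-ethoxy-2,3-dimethoxy-4-methylphenyl)-6-methylhepta-1,5-dien-3-ol | CCOc1cc(C(=C)[C@H](CC=C(C)C)O)c(OC)c(OC)c1C | intermediate
23 | angelic acid, (2Z)-2-methylbut-2-enoic acid | C/C=C(/C)C(O)=O | starting material
24 | (2Z)-2-methylbut-2-enoic 2,4,6-trichlorobenzoic anhydride | C/C=C(/C)C(=O)OC(=O)c1c(Cl)cc(Cl)cc1Cl | intermediate
25 | (3S)-2-(5-ethoxy-2,3-dimethoxy-4-methylphenyl)-6-methylhepta-1,5-dien-3-yl (2Z)-2-methylbut-2-enoate | CCOc1cc(C(=C)[C@H](CC=C(C)C)OC(=O)/C(C)=C\C)c(OC)c(OC)c1C | intermediate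
26 | (3S)-2-(5-methoxy-4-methyl-3,6-dioxocyclohexa-1,4-dien-1-yl)-6-methylhepta-1,5-dien-3-yl (2Z)-2-methylbut-2-enoate | C=C(C1=CC(=O)C(C)=C(OC)C1=O)[C@H](CC=C(C)C)OC(=O)/C(C)=C\C | target

**Step count**

Total steps: 11. Longest linear sequence: 10 steps (steps 2 to 11, from acrolein); step 1 is a one-step side branch that joins at step 6.

**Steps most likely to fail, with fallbacks**

Step 7. The risk is oligomerisation of the cross-conjugated ketene before the alkyne captures it, or thermal loss of ethylene from the alkynyl ether at the temperature needed for ring opening. The fallback generates the same ketene photochemically at room temperature by a Wolff rearrangement (the diazo ketone form of the benzannulation), so that capture precedes any heating. It sets out from 12 (made from 11 as in step 6) and comes back at 20. Transmetalation of 12 with ZnCl2 (THF, −78 °C to 0 °C) would give the vinylzinc chloride F1. Negishi coupling (Pd(PPh3)4, THF, rt) with (Z)-3-iodo-4-methoxybut-3-en-2-one F2, itself made from commercial 4-methoxybut-3-en-2-one with I2 and pyridine, would give the methyl ketone F3. Detrifluoroacetylative diazo transfer would proceed through the trifluoroacetyl diketone F4 (LiN(SiMe3)2, CF3CO2CH2CF3, THF, −78 °C) and then give the diazo ketone F5 (MsN3, Et3N, H2O, MeCN). Irradiation of F5 with 15 (medium-pressure Hg lamp, CH2Cl2, rt) should give 16 and then 17 at room temperature, and brief warming to 80 °C would complete the passage through 18 and 19 to 20.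

Step 6. The risk is 1,4 O-to-C silyl migration or β-elimination in the lithiated allyl ether competing with carbonyl addition, and premature electrocyclic opening of the strained enone during the acidic work-up. The fallback reverses the polarity and joins the fragments with palladium under neutral conditions. It sets out from 4 (partner 11) and comes back at 14. Addition–elimination of Bu3SnLi to 4 (THF, −78 °C) would give 4-methoxy-3-(tributylstannyl)cyclobut-2-en-1-one F6. Stille coupling of F6 with bromide 11 (Pd2(dba)3, P(2-furyl)3, DMF, rt to 40 °C) would then give 14 without a vinyllithium and without acid.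

Step 11. The risk is over-oxidation of the electron-rich alkenes by the one-electron oxidant, and competing dealkylation at the vicinal dimethoxy pair leading to an ortho-quinone. The fallback separates oxidation from hydrolysis. It sets out from 25 and comes back at 26. Anodic oxidation of 25 (carbon anode, undivided cell, MeOH, LiClO4, 2,6-lutidine, 0 °C, constant current) would give the quinone bis(ketal) F7 at the para-related alkoxylated carbons. Mild hydrolysis of F7 (aqueous AcOH, THF, rt) would then release quinone 26.

**Further compounds**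

F1 | step 7 | chlorido[(3S)-6-methyl-3-(triisopropylsilyloxy)hepta-1,5-dien-2-yl]zinc | Cl[Zn]C(=C)[C@H](CC=C(C)C)O[Si](C(C)C)(C(C)C)C(C)C
F2 | step 7 | (Z)-3-iodo-4-methoxybut-3-en-2-one | CO/C=C(\I)C(C)=O
F3 | step 7 | (5S)-3-(methoxymethylidene)-8-methyl-4-methylidene-5-(triisopropylsilyloxy)non-7-en-2-one, methoxy anti to the acetyl group | CO/C=C(\C(=C)[C@H](CC=C(C)C)O[Si](C(C)C)(C(C)C)C(C)C)C(C)=O
F4 | step 7 | (7S)-1,1,1-trifluoro-5-(methoxymethylidene)-10-methyl-6-methylidene-7-(triisopropylsilyloxy)undec-9-ene-2,4-dione | CO/C=C(\C(=C)[C@H](CC=C(C)C)O[Si](C(C)C)(C(C)C)C(C)C)C(=O)CC(=O)C(F)(F)F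
F5 | step 7 | (5S)-1-diazo-3-(methoxymethylidene)-8-methyl-4-methylidene-5-(triisopropylsilyloxy)non-7-en-2-one | CO/C=C(\C(=C)[C@H](CC=C(C)C)O[Si](C(C)C)(C(C)C)C(C)C)C(=O)C=[N+]=[N-]
F6 | step 6 | 4-methoxy-3-(tributylstannyl)cyclobut-2-en-1-one (racemic) | CCCC[Sn](CCCC)(CCCC)C1=CC(=O)C1OC
F7 | step 11 | (3S)-2-(3-ethoxy-3,5,6,6-tetramethoxy-4-methylcyclohexa-1,4-dien-1-yl)-6-methylhepta-1,5-dien-3-yl (2Z)-2-methylbut-2-enoate (both epimers at the mixed ketal carbon) | COC1=C(C)C(OC)(OCC)C=C(C(=C)[C@H](CC=C(C)C)OC(=O)/C(C)=C\C)C1(OC)OC
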